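**Retrosynthetic overview**
1. Target ⇐ desilylation and reagent-controlled reduction of C3=O in a bicyclic 3-oxo α-methylene-ε-lactone.
2. ε-Lactone ring (formed last), the C1–C15 bond, C1 and the exo-methylene ⇐ new 7-exo cross-Rauhut–Currier closure of a C12 acrylate onto the C1=C2–C3=O enone of the 14-membered carbocycle.
3. 14-Membered ring (formed first) ⇐ Nozaki–Hiyama–Kishi closure of C2–C3 (E-vinyl iodide + α-silyloxy aldehyde), then oxidation.
4. C11/C12 ⇐ Sharpless epoxidation of the SeO2-derived C13 allylic alcohol, SN2 extension at C13–C14, 5-exo lactonisation with inversion at C12. C4 ⇐ Sharpless epoxidation of a 2-substituted allyl alcohol, then hydride opening.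
5. Carbons: nerol (C6–C13, C19, C20, Z-C7=C8), methallyl alcohol (C3–C5, C18), tert-butyl acetate (C14, C1), Ohira–Bestmann carbon (C2), acryloyl chloride (C15–C17).

Assumption: the SMILES is taken literally, so the ring alkene is 7Z (C6 and C9 cis) and the configuration is 1R,3R,4S,11S,12R. Cembrane numbering is used: C1 = CH bearing C15, C16 = lactone C=O, C17 = exocyclic CH2, C18/C19/C20 = methyls on C4/C8/C12. TBS = tert-butyldimethylsilyl.

Step 1
Reactants: 1 nerol [(2Z)-3,7-dimethylocta-2,6-dien-1-ol]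
Product: 2 neryl bromide [(2Z)-1-bromo-3,7-dimethylocta-2,6-diene]
Conditions: PBr3 (0.4 equiv), Et2O, −10 °C, dark
Reagents that add atoms: phosphorus tribromide, BrP(Br)Br
Why: Low-temperature alcohol-to-bromide substitution through the phosphite ester converts the primary allylic alcohol without isomerising the Z-alkene that becomes C7=C8.

Step 2
Reactants: 2 neryl bromide; 3 methallyl alcohol (2-methylprop-2-en-1-ol)
Product: 5 (5Z)-6,10-dimethyl-2-methylideneundeca-5,9-dien-1-ol, via dilithiated methallyl alcohol 4 (not isolated)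
Conditions: 3, n-BuLi (2 equiv per 3), TMEDA, Et2O/hexane, 0 °C to rt; then 2, THF, −78 to 0 °C; H2O
Reagents that add atoms: none
Why: Dianion alkylation: the 2-(oxidomethyl)allyl dianion has two equivalent CH2 termini and attacks the primary allylic bromide by SN2, forming C5–C6 with the Z-alkene intact.

Step 3
Reactants: 5 (5Z)-6,10-dimethyl-2-methylideneundeca-5,9-dien-1-ol
Product: 6 [(2S)-2-[(3Z)-4,8-dimethylnona-3,7-dien-1-yl]oxiran-2-yl]methanol
Conditions: Ti(OiPr)4 (10 mol %), L-(+)-DIPT (12 mol %), t-BuOOH, 4 Å MS, CH2Cl2, −25 °C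
Reagents that add atoms: tert-butyl hydroperoxide, CC(C)(C)OO
Why: Sharpless asymmetric epoxidation acts only on the allylic alcohol, and the L-(+)-tartrate delivers oxygen to the face that gives the (S)-oxirane, which sets C4.

Step 4
Reactants: 6 [(2S)-2-[(3Z)-4,8-dimethylnona-3,7-dien-1-yl]oxiran-2-yl]methanol
Product: 7 (2S,5Z)-2,6,10-trimethylundeca-5,9-diene-1,2-diol
Conditions: LiAlH4, THF, 0 °C; aq. work-up
Reagents that add atoms: none
Why: SN2 hydride opening of the 2,2-disubstituted epoxide at its CH2 terminus turns that carbon into the C18 methyl and leaves the C4–O bond (4S) untouched.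

Step 5
Reactants: 7 (2S,5Z)-2,6,10-trimethylundeca-5,9-diene-1,2-diol
Product: 8 (2S,5Z)-1,2-bis(TBSO)-2,6,10-trimethylundeca-5,9-diene
Conditions: TBSOTf (2.6 equiv), 2,6-lutidine, CH2Cl2, 0 °C to rt
Reagents that add atoms: tert-butyldimethylsilyl triflate, CC(C)(C)[Si](C)(C)OS(=O)(=O)C(F)(F)F
Why: Silyl triflate silylation is strong enough to cap both the primary C3–OH and the tertiary C4–OH in one operation.

Step 6
Reactants: 8 (2S,5Z)-1,2-bis(TBSO)-2,6,10-trimethylundeca-5,9-diene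
Product: 9 (2E,6Z,10S)-10,11-bis(TBSO)-2,6,10-trimethylundeca-2,6-dien-1-ol
Conditions: SeO2 (10 mol %), salicylic acid (10 mol %), t-BuOOH, CH2Cl2, rt (stopped at partial conversion, 8 recycled)
Reagents that add atoms: tert-butyl hydroperoxide, CC(C)(C)OO
Why: Catalytic SeO2 allylic oxidation (ene reaction, then [2,3]-shift) prefers the unhindered terminal isopropylidene and oxidises only its E-methyl, giving the E-allylic alcohol at C13.

Step 7
Reactants: 9 (2E,6Z,10S)-10,11-bis(TBSO)-2,6,10-trimethylundeca-2,6-dien-1-ol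
Product: 10 [(2S,3S)-3-[(3Z,7S)-7,8-bis(TBSO)-3,7-dimethyloct-3-en-1-yl]-2-methyloxiran-2-yl]methanol
Conditions: Ti(OiPr)4 (10 mol %), L-(+)-DET (13 mol %), t-BuOOH, 4 Å MS, CH2Cl2, −20 °C
Reagents that add atoms: tert-butyl hydroperoxide, CC(C)(C)OO
Why: Sharpless asymmetric epoxidation of the E-2-methyl allylic alcohol with L-(+)-tartrate gives the (2S,3S)-epoxide, i.e. 11S,12S, and the unactivated C7=C8 alkene does not react.

Step 8
Reactants: 10 [(2S,3S)-3-[(3Z,7S)-7,8-bis(TBSO)-3,7-dimethyloct-3-en-1-yl]-2-methyloxiran-2-yl]methanol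
Product: 11 [(2S,3S)-3-[(3Z,7S)-7,8-bis(TBSO)-3,7-dimethyloct-3-en-1-yl]-2-methyloxiran-2-yl]methyl trifluoromethanesulfonate
Conditions: Tf2O (1.1 equiv), 2,6-lutidine, CH2Cl2, −78 °C; cold aqueous wash, used at once
Reagents that add atoms: trifluoromethanesulfonic anhydride, O=S(=O)(OS(=O)(=O)C(F)(F)F)C(F)(F)F
Why: O-Sulfonylation of the only free hydroxyl gives a triflate with no β-hydrogen, so it cannot eliminate and survives long enough for the next step.

Step 9
Reactants: 11 epoxy triflate; 12 tert-butyl acetate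
Product: 14 tert-butyl 3-[(2S,3S)-3-[(3Z,7S)-7,8-bis(TBSO)-3,7-dimethyloct-3-en-1-yl]-2-methyloxiran-2-yl]propanoate, via lithium enolate of tert-butyl acetate 13 (not isolated)
Conditions: 12, LDA, THF, −78 °C; then 11, DMPU, −78 to −40 °C
Reagents that add atoms: none
Why: Ester enolate alkylation (SN2) at the oxirane-activated CH2–OTf forms C13–C14 faster than any attack on the hindered trisubstituted epoxide, and no stereocentre is touched.

Step 10
Reactants: 14 γ,δ-epoxy tert-butyl ester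
Product: 15 (5R)-5-[(1S,4Z,8S)-8,9-bis(TBSO)-1-hydroxy-4,8-dimethylnon-4-en-1-yl]-5-methyloxolan-2-one
Conditions: CSA (20 mol %), anhydrous CH2Cl2, 0 °C to rt
Reagents that add atoms: none
Why: Acid-catalysed 5-exo epoxide-opening lactonisation: the ester carbonyl oxygen attacks tertiary C12 with inversion (12S to 12R), C11–O is retained (11S), tert-butyl leaves as isobutene, and the nearby internal O-nucleophile outruns cation–olefin cyclisation with C7=C8.

Step 11
Reactants: 15 hydroxy γ-lactone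
Product: 16 (5R)-5-[(1S,4Z,8S)-1,8,9-tris(TBSO)-4,8-dimethylnon-4-en-1-yl]-5-methyloxolan-2-one
Conditions: TBSOTf (1.5 equiv), 2,6-lutidine, CH2Cl2, 0 °C
Reagents that add atoms: tert-butyldimethylsilyl triflate, CC(C)(C)[Si](C)(C)OS(=O)(=O)C(F)(F)F
Why: Silyl triflate silylation protects the hindered secondary C11–OH so that later only the C12 oxygen can be acylated.

Step 12
Reactants: 16 tris-TBS γ-lactone
Product: 17 (5R)-5-[(1S,4Z,8S)-1,8,9-tris(TBSO)-4,8-dimethylnon-4-en-1-yl]-5-methyloxolan-2-ol (anomer mixture)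
Conditions: DIBAL-H (1.1 equiv), CH2Cl2, −78 °C; aq. work-up
Reagents that add atoms: none
Why: Partial reduction of the lactone stops at the stable aluminium hemiacetal at −78 °C and gives the lactol.

Step 13
Reactants: 17 lactol
Product: 18 (5R,6S,9Z,13S)-6,13,14-tris(TBSO)-5,9,13-trimethyltetradec-9-en-1-yn-5-ol
Conditions: Ohira–Bestmann reagent, K2CO3, MeOH, 0 °C to rt
Reagents that add atoms: dimethyl (1-diazo-2-oxopropyl)phosphonate, CC(=O)C(=[N+]=[N-])P(=O)(OC)OC
Why: Seyferth–Gilbert homologation (Ohira–Bestmann variant) irreversibly traps the open hydroxy-aldehyde tautomer of the lactol, adding C2 as a terminal alkyne and freeing the tertiary C12–OH.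

Step 14
Reactants: 18 alkynol
Product: 20 (1E,5R,6S,9Z,13S)-1-iodo-6,13,14-tris(TBSO)-5,9,13-trimethyltetradeca-1,9-dien-5-ol, via alkenylzirconocene chloride 19 (not isolated)
Conditions: Cp2Zr(H)Cl (2.3 equiv), THF, rt, dark; then I2, 0 °C; aq. work-up
Reagents that add atoms: iodine, II
Why: Schwartz hydrozirconation adds syn with Zr at the terminal carbon (one equivalent is used up by the OH), and iodinolysis with retention gives only the E-vinyl iodide while the trisubstituted alkene stays inert.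

Step 15
Reactants: 20 vinyl iodide alcohol; 21 acryloyl chloride
Product: 22 (1E,5R,6S,9Z,13S)-1-iodo-6,13,14-tris(TBSO)-5,9,13-trimethyltetradeca-1,9-dien-5-yl prop-2-enoate
Conditions: 21 (3 equiv), iPr2NEt, DMAP (0.5 equiv), BHT (trace), CH2Cl2, 0 °C to rt
Reagents that add atoms: none
Why: DMAP-catalysed acylation of the only free hydroxyl makes the hindered tertiary C12–O–C16 ester bond intermolecularly, so no late lactonisation onto a tertiary alcohol is needed.

Step 16
Reactants: 22 acrylate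
Product: 23 (1E,5R,6S,9Z,13S)-14-hydroxy-1-iodo-6,13-bis(TBSO)-5,9,13-trimethyltetradeca-1,9-dien-5-yl prop-2-enoate
Conditions: HF·pyridine, pyridine, THF, 0 °C
Reagents that add atoms: none
Why: Selective fluoride desilylation: the primary silyl ether is cleaved much faster than the hindered secondary (C11) and tertiary (C4) ones, and the acrylate and vinyl iodide are inert.

Step 17
Reactants: 23 primary alcohol
Product: 24 (1E,5R,6S,9Z,13S)-1-iodo-5,9,13-trimethyl-14-oxo-6,13-bis(TBSO)tetradeca-1,9-dien-5-yl prop-2-enoate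
Conditions: Dess–Martin periodinane, CH2Cl2, rt
Reagents that add atoms: none
Why: Dess–Martin oxidation gives the C3 aldehyde, which cannot epimerise because C4 is quaternary.

Step 18
Reactants: 24 iodo aldehyde
Product: 25 (1E,4S,7Z,11S,12R)-3-hydroxy-4,11-bis(TBSO)-4,8,12-trimethylcyclotetradeca-1,7-dien-12-yl prop-2-enoate (cembrane numbering, C3 epimers)
Conditions: CrCl2 (10 equiv), NiCl2 (1 mol % of Cr), DMSO/THF, 0.003 M, slow addition, rt; aq. work-up
Reagents that add atoms: none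
Why: Nozaki–Hiyama–Kishi macrocyclisation: the alkenylchromium(III) species adds only to the aldehyde (esters, acrylate and silyl ethers are tolerated), closing C2–C3 and the 14-membered ring with the E-alkene retained.

Step 19
Reactants: 25 macrocyclic allylic alcohol
Product: 26 (1E,4S,7Z,11S,12R)-4,11-bis(TBSO)-4,8,12-trimethyl-3-oxocyclotetradeca-1,7-dien-12-yl prop-2-enoate (cembrane numbering)
Conditions: Dess–Martin periodinane, CH2Cl2, rt
Reagents that add atoms: none
Why: Dess–Martin oxidation merges both C3 epimers into one E-enone, and no oxa-Michael reaction can occur because the C12 oxygen is already acylated.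

Step 20
Reactants: 26 macrocyclic enone acrylate
Product: 27 (1R,4S,7Z,11S,12R)-4,11-bis(TBSO)-3-oxocembra-7,15(17)-dien-16,12-olide
Conditions: (S)-P1 (20 mol %; P1 = N-[3,5-bis(trifluoromethyl)phenyl]-N'-[(2S)-1-(dimethylphosphanyl)-3,3-dimethylbutan-2-yl]thiourea, new catalyst), 2-naphthol (20 mol %), toluene/t-AmOH 9:1, 0.005 M, 25 °C, Ar
Reagents that add atoms: none
Why: Proposed new method: a catalytic 7-exo-trig cross-Rauhut–Currier lactone annulation in which the small, strongly nucleophilic dialkylphosphine arm of the new bifunctional catalyst P1 adds reversibly only to the unsubstituted acrylate terminus C17 (the β-alkylated, ring-embedded enone is too hindered to act as donor), the resulting phosphonium ester enolate attacks C1 of the thiourea-bound enone (the gem-disubstituted C12 and the preorganising 14-ring offset the usual entropic penalty of seven-ring closure), 2-naphthol shuttles H from C15 to C2 and E1cB loss of P1 unveils C15=C17, so one step makes the C1–C15 bond, the ε-lactone ring and the exo-methylene; C1 is expected as 1R (Re-face attack) because only the chair-like oxepanone transition state with both macrocycle arms (C2 on C1, C11 on C12) pseudo-equatorial and C20 axial avoids transannular strain, a bias that the (S)-catalyst should reinforce through its hydrogen bond to C3=O and that reversibility of the Michael step can correct; the closest known reaction type is the phosphine- or phosphinothiourea-catalysed intramolecular Rauhut–Currier (vinylogous Morita–Baylis–Hillman) cycloisomerisation of tethered bis-enones to five- and six-membered carbocycles, which has not been shown for an acrylate ester donor or for closing a seven-membered α-methylene lactone.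

Step 21
Reactants: 27 bicyclic keto lactone
Product: 28 (1R,3R,4S,7Z,11S,12R)-3-hydroxy-4,11-bis(TBSO)cembra-7,15(17)-dien-16,12-olide
Conditions: (S)-Me-CBS (0.5–1 equiv), catecholborane, toluene, −78 to −40 °C; aq. work-up
Reagents that add atoms: none
Why: Corey–Bakshi–Shibata reduction: with quaternary C4 as the large and C2H2 as the small group, the (S)-oxazaborolidine delivers hydride to the Si face of C3=O to give 3R, catecholborane leaves the α-methylene lactone and C7=C8 untouched, and the neutral borate avoids alkoxide-driven translactonisation.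

Step 22
Reactants: 28 bis-TBS ether
Product: 29 (1R,3R,4S,7Z,11S,12R)-3,4,11-trihydroxycembra-7,15(17)-dien-16,12-olide (CNP0263298.1)
Conditions: HF·pyridine, THF, 0 °C to rt (polypropylene vessel)
Reagents that add atoms: none
Why: Global fluoride desilylation under mildly acidic, non-nucleophilic conditions frees C4–OH and C11–OH without conjugate addition to the α-methylene lactone or base-induced lactone migration.

**Compound list**
1 | nerol, (2Z)-3,7-dimethylocta-2,6-dien-1-ol | CC(C)=CCC/C(C)=C\CO | starting material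
2 | neryl bromide | CC(C)=CCC/C(C)=C\CBr | intermediate
3 | methallyl alcohol (2-methylprop-2-en-1-ol) | C=C(C)CO | starting material
4 | dilithiated methallyl alcohol (not isolated) | [Li]CC(=C)CO[Li] | intermediate
5 | (5Z)-6,10-dimethyl-2-methylideneundeca-5,9-dien-1-ol | CC(C)=CCC/C(C)=C\CCC(=C)CO | intermediate
6 | [(2S)-2-[(3Z)-4,8-dimethylnona-3,7-dien-1-yl]oxiran-2-yl]methanol | CC(C)=CCC/C(C)=C\CC[C@]1(CO)CO1 | intermediate
7 | (2S,5Z)-2,6,10-trimethylundeca-5,9-diene-1,2-diol | CC(C)=CCC/C(C)=C\CC[C@](O)(CO)C | intermediate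
8 | (2S,5Z)-1,2-bis(TBSO)-2,6,10-trimethylundeca-5,9-diene | CC(C)=CCC/C(C)=C\CC[C@](O[Si](C)(C)C(C)(C)C)(CO[Si](C)(C)C(C)(C)C)C | intermediate
9 | (2E,6Z,10S)-10,11-bis(TBSO)-2,6,10-trimethylundeca-2,6-dien-1-ol | OC/C(C)=C/CC/C(C)=C\CC[C@](O[Si](C)(C)C(C)(C)C)(CO[Si](C)(C)C(C)(C)C)C | intermediate
10 | (11S,12S)-epoxy alcohol, [(2S,3S)-3-[(3Z,7S)-7,8-bis(TBSO)-3,7-dimethyloct-3-en-1-yl]-2-methyloxiran-2-yl]methanol | OC[C@]1(C)O[C@H]1CC/C(C)=C\CC[C@](O[Si](C)(C)C(C)(C)C)(CO[Si](C)(C)C(C)(C)C)C | intermediate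
11 | triflate of 10 | O=S(=O)(OC[C@]1(C)O[C@H]1CC/C(C)=C\CC[C@](O[Si](C)(C)C(C)(C)C)(CO[Si](C)(C)C(C)(C)C)C)C(F)(F)F | intermediate
12 | tert-butyl acetate | CC(=O)OC(C)(C)C | starting material
13 | lithium enolate of tert-butyl acetate (not isolated) | C=C(O[Li])OC(C)(C)C | intermediate
14 | tert-butyl 3-[(2S,3S)-3-[(3Z,7S)-7,8-bis(TBSO)-3,7-dimethyloct-3-en-1-yl]-2-methyloxiran-2-yl]propanoate | CC(C)(C)OC(=O)CC[C@]1(C)O[C@H]1CC/C(C)=C\CC[C@](O[Si](C)(C)C(C)(C)C)(CO[Si](C)(C)C(C)(C)C)C | intermediate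
15 | (5R)-5-[(1S,4Z,8S)-8,9-bis(TBSO)-1-hydroxy-4,8-dimethylnon-4-en-1-yl]-5-methyloxolan-2-one | O=C1CC[C@@](C)(O1)[C@@H](O)CC/C(C)=C\CC[C@](O[Si](C)(C)C(C)(C)C)(CO[Si](C)(C)C(C)(C)C)C | intermediate
16 | (5R)-5-[(1S,4Z,8S)-1,8,9-tris(TBSO)-4,8-dimethylnon-4-en-1-yl]-5-methyloxolan-2-one | O=C1CC[C@@](C)(O1)[C@@H](O[Si](C)(C)C(C)(C)C)CC/C(C)=C\CC[C@](O[Si](C)(C)C(C)(C)C)(CO[Si](C)(C)C(C)(C)C)C | intermediate
17 | lactol of 16 (anomer mixture) | OC1CC[C@@](C)(O1)[C@@H](O[Si](C)(C)C(C)(C)C)CC/C(C)=C\CC[C@](O[Si](C)(C)C(C)(C)C)(CO[Si](C)(C)C(C)(C)C)C | intermediate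
18 | (5R,6S,9Z,13S)-6,13,14-tris(TBSO)-5,9,13-trimethyltetradec-9-en-1-yn-5-ol | C#CCC[C@@](C)(O)[C@@H](O[Si](C)(C)C(C)(C)C)CC/C(C)=C\CC[C@](O[Si](C)(C)C(C)(C)C)(CO[Si](C)(C)C(C)(C)C)C | intermediate
19 | (E)-alkenylzirconocene chloride, C12–O also zirconated (not isolated; Cp drawn η1) | Cl[Zr](C1C=CC=C1)(C1C=CC=C1)/C=C/CC[C@@](C)(O[Zr](Cl)(C1C=CC=C1)C1C=CC=C1)[C@@H](O[Si](C)(C)C(C)(C)C)CC/C(C)=C\CC[C@](O[Si](C)(C)C(C)(C)C)(CO[Si](C)(C)C(C)(C)C)C | intermediate
20 | (1E,5R,6S,9Z,13S)-1-iodo-6,13,14-tris(TBSO)-5,9,13-trimethyltetradeca-1,9-dien-5-ol | I/C=C/CC[C@@](C)(O)[C@@H](O[Si](C)(C)C(C)(C)C)CC/C(C)=C\CC[C@](O[Si](C)(C)C(C)(C)C)(CO[Si](C)(C)C(C)(C)C)C | intermediate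
21 | acryloyl chloride | C=CC(=O)Cl | starting material
22 | acrylate of 20 | I/C=C/CC[C@@](C)(OC(=O)C=C)[C@@H](O[Si](C)(C)C(C)(C)C)CC/C(C)=C\CC[C@](O[Si](C)(C)C(C)(C)C)(CO[Si](C)(C)C(C)(C)C)C | intermediate
23 | primary (C3) alcohol from 22 | I/C=C/CC[C@@](C)(OC(=O)C=C)[C@@H](O[Si](C)(C)C(C)(C)C)CC/C(C)=C\CC[C@](O[Si](C)(C)C(C)(C)C)(CO)C | intermediate
24 | C3 aldehyde | I/C=C/CC[C@@](C)(OC(=O)C=C)[C@@H](O[Si](C)(C)C(C)(C)C)CC/C(C)=C\CC[C@](O[Si](C)(C)C(C)(C)C)(C=O)C | intermediate
25 | 14-membered allylic alcohol, (1E,4S,7Z,11S,12R), C3 epimers, C12 acrylate | OC1/C=C/CC[C@@](C)(OC(=O)C=C)[C@@H](O[Si](C)(C)C(C)(C)C)CC/C(C)=C\CC[C@@]1(O[Si](C)(C)C(C)(C)C)C | intermediate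
26 | 14-membered E-enone, (1E,4S,7Z,11S,12R), C12 acrylate | O=C1/C=C/CC[C@@](C)(OC(=O)C=C)[C@@H](O[Si](C)(C)C(C)(C)C)CC/C(C)=C\CC[C@@]1(O[Si](C)(C)C(C)(C)C)C | intermediate
27 | (1R,4S,7Z,11S,12R)-4,11-bis(TBSO)-3-oxocembra-7,15(17)-dien-16,12-olide | C=C1C(=O)O[C@]2(C)CC[C@@H]1CC(=O)[C@@](C)(O[Si](C)(C)C(C)(C)C)CC/C=C(/C)CC[C@@H]2O[Si](C)(C)C(C)(C)C | intermediate
28 | (1R,3R,4S,7Z,11S,12R)-3-hydroxy-4,11-bis(TBSO)cembra-7,15(17)-dien-16,12-olide | C=C1C(=O)O[C@]2(C)CC[C@@H]1C[C@@H](O)[C@@](C)(O[Si](C)(C)C(C)(C)C)CC/C=C(/C)CC[C@@H]2O[Si](C)(C)C(C)(C)C | intermediate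
29 | (1R,3R,4S,7Z,11S,12R)-3,4,11-trihydroxycembra-7,15(17)-dien-16,12-olide (CNP0263298.1) | C=C1C(=O)O[C@]2(C)CC[C@@H]1C[C@@H](O)[C@@](C)(O)CC/C=C(/C)CC[C@@H]2O | target

**Totals**
Total step count: 22. Longest linear sequence: 22 steps from nerol. Compounds 3, 12 and 21 are bought and enter directly.

**The three steps most likely to fail**

1. **Step 20 (the new reaction).**
   - Risk: seven-ring closure may lose to acrylate oligomerisation, or the wrong C1 epimer may form.
   - Fallback (known chemistry only), sets out from 20 and comes back at 27. Esterify the tertiary alcohol of 20 with diethylphosphonoacetic acid (DCC, DMAP) to the diethylphosphonoacetate ester F1. Remove the primary silyl group (HF·pyridine) to give the primary alcohol F2, and oxidise (Dess–Martin) to the aldehyde F3. Close the ring by Nozaki–Hiyama–Kishi coupling to the macrocyclic allylic alcohol F4, and oxidise to the macrocyclic enone phosphonoacetate F5. Cyclise with LiCl/DBU in MeCN by reversible intramolecular Michael addition of the phosphonate-stabilised carbanion to C1; thermodynamic control should favour the diequatorial 1R isomer and gives the α-phosphono ε-lactone F6. Install the methylene by Horner–Wadsworth–Emmons reaction with formaldehyde (K2CO3, aq. CH2O, THF), which gives 27.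

2. **Step 9.**
   - Risk: SN2 at a CH2–OTf next to a fully substituted oxirane carbon may be too slow, so the triflate decomposes.
   - Fallback, sets out from 10 and comes back at 14. Oxidise 10 (Dess–Martin) to the epoxy aldehyde F7. Olefinate with tert-butyl (triphenylphosphoranylidene)acetate to the (E)-γ,δ-epoxy enoate F8. Saturate only the disubstituted conjugated alkene with diimide (2-nitrobenzenesulfonyl hydrazide, Et3N), which gives 14.

3. **Step 21.**
   - Risk: the ketone sits between a quaternary silyloxy carbon and the macrocycle and may resist the CBS catalyst or reduce with poor selectivity.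
   - Fallback, sets out from 27 and comes back at 29. Desilylate first (HF·pyridine) to the keto diol F9. Then reduce under substrate control with Zn(BH4)2 (Et2O/CH2Cl2, −30 °C). Chelation of Zn between C3=O and the free C4–OH (Cram chelate) exposes the face flanked by the C18 methyl, which is also the peripheral face of the ring. Hydride attack there gives 3R and therefore 29 directly.

**Further compounds**
F1 | step 20 | (1E,5R,6S,9Z,13S)-1-iodo-6,13,14-tris(TBSO)-5,9,13-trimethyltetradeca-1,9-dien-5-yl 2-(diethoxyphosphoryl)acetate | I/C=C/CC[C@@](C)(OC(=O)CP(=O)(OCC)OCC)[C@@H](O[Si](C)(C)C(C)(C)C)CC/C(C)=C\CC[C@](O[Si](C)(C)C(C)(C)C)(CO[Si](C)(C)C(C)(C)C)C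
F2 | step 20 | primary (C3) alcohol from F1 | I/C=C/CC[C@@](C)(OC(=O)CP(=O)(OCC)OCC)[C@@H](O[Si](C)(C)C(C)(C)C)CC/C(C)=C\CC[C@](O[Si](C)(C)C(C)(C)C)(CO)C
F3 | step 20 | C3 aldehyde from F2 | I/C=C/CC[C@@](C)(OC(=O)CP(=O)(OCC)OCC)[C@@H](O[Si](C)(C)C(C)(C)C)CC/C(C)=C\CC[C@](O[Si](C)(C)C(C)(C)C)(C=O)C
F4 | step 20 | 14-membered allylic alcohol (C3 epimers) with C12 diethylphosphonoacetate | OC1/C=C/CC[C@@](C)(OC(=O)CP(=O)(OCC)OCC)[C@@H](O[Si](C)(C)C(C)(C)C)CC/C(C)=C\CC[C@@]1(O[Si](C)(C)C(C)(C)C)C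
F5 | step 20 | 14-membered E-enone with C12 diethylphosphonoacetate | O=C1/C=C/CC[C@@](C)(OC(=O)CP(=O)(OCC)OCC)[C@@H](O[Si](C)(C)C(C)(C)C)CC/C(C)=C\CC[C@@]1(O[Si](C)(C)C(C)(C)C)C
F6 | step 20 | (1R,4S,7Z,11S,12R)-15-(diethoxyphosphoryl)-4,11-bis(TBSO)-3-oxo-17-norcembr-7-en-16,12-olide (C15 epimers) | CCOP(=O)(OCC)C1C(=O)O[C@]2(C)CC[C@@H]1CC(=O)[C@@](C)(O[Si](C)(C)C(C)(C)C)CC/C=C(/C)CC[C@@H]2O[Si](C)(C)C(C)(C)C
F7 | step 9 | (2R,3S)-3-[(3Z,7S)-7,8-bis(TBSO)-3,7-dimethyloct-3-en-1-yl]-2-methyloxirane-2-carbaldehyde | O=C[C@]1(C)O[C@H]1CC/C(C)=C\CC[C@](O[Si](C)(C)C(C)(C)C)(CO[Si](C)(C)C(C)(C)C)C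
F8 | step 9 | tert-butyl (2E)-3-[(2S,3S)-3-[(3Z,7S)-7,8-bis(TBSO)-3,7-dimethyloct-3-en-1-yl]-2-methyloxiran-2-yl]prop-2-enoate | CC(C)(C)OC(=O)/C=C/[C@]1(C)O[C@H]1CC/C(C)=C\CC[C@](O[Si](C)(C)C(C)(C)C)(CO[Si](C)(C)C(C)(C)C)C
F9 | step 21 | (1R,4S,7Z,11S,12R)-4,11-dihydroxy-3-oxocembra-7,15(17)-dien-16,12-olide | C=C1C(=O)O[C@]2(C)CC[C@@H]1CC(=O)[C@@](C)(O)CC/C=C(/C)CC[C@@H]2O
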